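**Plan**
Cuts, in retrosynthetic order: the C1–C3' bond to the coumarin (oxocarbenium C-alkylation); the C3–acyl bond (C3-lithiation of the enol ether, Weinreb acylation); the O2–C1 bond of the dihydropyran with a C1–C4 bond put back, giving a 2-formylcyclobutanol; the cyclobutane bonds C7a–C4a and C1–C4 (ketene–alkene [2+2]).
Enabling feature: the ring O2–C3=C4–C4a–C7a–C1 is an enol hemiacetal in which O2=C3 is a formyl group on C4 and C1 a carbinol carbon. It is therefore the cyclobutane C1–C7a–C4a–C4 with that C=O unit inserted into the C1–C4 bond, i.e. a strained aldol whose retro-aldol and O-reclosure is a two-atom ring expansion.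
Forward order: (S)-citronellic acid is oxidised at C8; the [2+2] builds cyclopentane and cyclobutane together; reduction and oxidation then trigger expansion of the four-ring to the cyclopenta[c]pyran lactol; C3 is acylated; the coumarin is attached at C1; the silyl ether is removed.
Stereochemistry: C7 from (S)-citronellic acid; C4a and C7a from the suprafacial [2+2] (cis fusion, methyl exo); C1 from convex-face attack on the oxocarbenium ion; the side-chain carbinol from (R)-2-hydroxy-3-methylbutanoic acid.

Key step: step 5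

Remark: the carbinol centre of 7 and 8 and the acetal centre of 10, 11 and 16 are drawn as the expected major isomers; these centres are erased later, so their configuration is inconsequential.

Step 1
Reactants: 1 (3S)-3,7-dimethyloct-6-enoic acid [(S)-citronellic acid]
Product: 2 (3S,6E)-8-hydroxy-3,7-dimethyloct-6-enoic acid
Conditions: SeO2 (cat.), t-BuOOH (aq.), CH2Cl2, rt; then NaBH4, MeOH, 0 °C
Reagents that add atoms: selenium dioxide O=[Se]=O; tert-butyl hydroperoxide CC(C)(C)OO
Why: Selenium dioxide allylic oxidation (Riley oxidation: ene reaction then [2,3]-sigmatropic shift, t-BuOOH as terminal oxidant) is selective for the (E)-methyl group of a trisubstituted gem-dimethyl alkene, so the 6E allylic alcohol should form without touching the C3 stereocentre, and the borohydride treatment returns any over-oxidised enal to 2.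

Step 2
Reactants: 2 (3S,6E)-8-hydroxy-3,7-dimethyloct-6-enoic acid
Product: 3 (3S,6E)-8-(acetyloxy)-3,7-dimethyloct-6-enoic acid
Conditions: Ac2O, pyridine, DMAP (cat.), CH2Cl2, 0 °C to rt; aqueous work-up
Reagents that add atoms: acetic anhydride CC(=O)OC(C)=O
Why: DMAP-catalysed O-acetylation masks the allylic alcohol for the acid chloride chemistry, the mixed anhydride formed at the acid is hydrolysed on work-up, and no stereocentre is involved.

Step 3
Reactants: 3 (3S,6E)-8-(acetyloxy)-3,7-dimethyloct-6-enoic acid
Product: 6 [(1S,4S,5R,7S)-4,7-dimethyl-6-oxobicyclo[3.2.0]heptan-7-yl]methyl acetate, via acid chloride 4 (not isolated), via ketene 5 (not isolated)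
Conditions: (COCl)2, DMF (cat.), CH2Cl2, 0 °C to rt, concentrate; slow addition to Et3N, toluene, reflux, high dilution
Reagents that add atoms: none
Why: Intramolecular ketene–alkene [2+2] cycloaddition: the electrophilic ketene carbon bonds to the more substituted alkene carbon, which gives the fused bicyclo[3.2.0]heptan-6-one, the four-membered ring enforces the cis ring fusion (suprafacial addition to the alkene), and the chain methyl group should take the exo position of the forming cyclopentane away from the developing cyclobutanone, which sets both ring-fusion centres relative to the citronellic stereocentre; a minor endo-methyl isomer would be removed by chromatography.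

Step 4
Reactants: 6 [(1S,4S,5R,7S)-4,7-dimethyl-6-oxobicyclo[3.2.0]heptan-7-yl]methyl acetate
Product: 7 (1S,4S,5R,6R,7S)-7-(hydroxymethyl)-4,7-dimethylbicyclo[3.2.0]heptan-6-ol
Conditions: LiAlH4, THF, 0 °C
Reagents that add atoms: none
Why: Hydride reduction converts the cyclobutanone into the cyclobutanol (attack from the convex exo face should give the endo alcohol, whose configuration is inconsequential) and cleaves the acetate in the same operation.

Step 5
Reactants: 7 (1S,4S,5R,6R,7S)-7-(hydroxymethyl)-4,7-dimethylbicyclo[3.2.0]heptan-6-ol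
Product: 10 (1R,4aS,7S,7aR)-4,7-dimethyl-1,4a,5,6,7,7a-hexahydrocyclopenta[c]pyran-1-ol (nepetalactol), via hydroxy aldehyde 8 (not isolated), via iridodial 9 (not isolated)
Conditions: TEMPO (cat.), PhI(OAc)2, CH2Cl2, rt; aq. Na2S2O3/NaHCO3 wash; then K2CO3 (cat.), MeOH, 0 °C to rt
Reagents that add atoms: none
Why: TEMPO/PhI(OAc)2 should oxidise only the primary neopentyl alcohol of 7 (oxoammonium oxidation is sterically selective and oxidation of the cyclobutanol is further disfavoured by I-strain) to give the 2-formylcyclobutanol 8, which should persist until base is added because its endo hydroxyl and exo formyl groups are trans and cannot fragment through a cyclic retro-ene path. Carbonate then forms the C1 alkoxide, which undergoes strain-driven retro-aldol cleavage of the C1–C4 cyclobutane bond to the aldehyde enolate (iridodial 9 after proton transfer), and the enol oxygen recloses on the liberated C1 aldehyde, so that the C=O unit of the formyl group is formally inserted into the C1–C4 bond (net 1,3-shift of C1 from carbon to oxygen, four- to six-membered ring). The closest known reaction type is the de Mayo retro-aldol fragmentation of 2-acylcyclobutanols combined with the dialdehyde-to-lactol ring closure of iridoid hemiacetals. The pyran ring closes by 6-exo-trig attack of the enol oxygen on the aldehyde carbon, with the enol C3=C4 bond endocyclic. The only new stereocentre, C1, is a hemiacetal centre under thermodynamic control (hydroxyl on the convex face) and is erased in step 11, while C4a and C7 are untouched and the epimerisable C7a is held by the preference of the lactol for the cis-fused ring with C1 trans to the C7 methyl. The step needs oxidation of the primary over the secondary alcohol and no over-oxidation of the lactol, which the order of events secures because the lactol forms only after the oxidant has been washed out.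

Step 6
Reactants: 10 (1R,4aS,7S,7aR)-4,7-dimethyl-1,4a,5,6,7,7a-hexahydrocyclopenta[c]pyran-1-ol
Product: 11 tert-butyl{[(1S,4aS,7S,7aR)-4,7-dimethyl-1,4a,5,6,7,7a-hexahydrocyclopenta[c]pyran-1-yl]oxy}dimethylsilane
Conditions: TBSCl, imidazole, DMF, rt
Reagents that add atoms: tert-butyldimethylsilyl chloride CC(C)(C)[Si](C)(C)Cl
Why: Imidazole-mediated silylation of the lactol hydroxyl locks the ring form as a silyl acetal that tolerates organolithium reagents and later serves as the leaving group at C1; the anomeric configuration is inconsequential.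

Step 7
Reactants: 12 (2R)-2-hydroxy-3-methylbutanoic acid
Product: 13 (2R)-2-hydroxy-N-methoxy-N,3-dimethylbutanamide
Conditions: MeNHOMe·HCl, EDC·HCl, HOBt, N-methylmorpholine, CH2Cl2, 0 °C to rt
Reagents that add atoms: N,O-dimethylhydroxylamine hydrochloride CNOC.Cl
Why: Carbodiimide/HOBt amide coupling (Weinreb amide formation) of the α-hydroxy acid does not activate the stereocentre toward epimerisation, so the R configuration from the chiral pool should be retained.

Step 8
Reactants: 13 (2R)-2-hydroxy-N-methoxy-N,3-dimethylbutanamide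
Product: 14 (2R)-2-[(tert-butyldimethylsilyl)oxy]-N-methoxy-N,3-dimethylbutanamide
Conditions: TBSCl, imidazole, DMF, rt
Reagents that add atoms: tert-butyldimethylsilyl chloride CC(C)(C)[Si](C)(C)Cl
Why: Standard silyl ether formation protects the secondary alcohol against the vinyllithium reagent and leaves the stereocentre untouched.

Step 9
Reactants: 11 tert-butyl{[(1S,4aS,7S,7aR)-4,7-dimethyl-1,4a,5,6,7,7a-hexahydrocyclopenta[c]pyran-1-yl]oxy}dimethylsilane; 14 (2R)-2-[(tert-butyldimethylsilyl)oxy]-N-methoxy-N,3-dimethylbutanamide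
Product: 16 (2R)-2-[(tert-butyldimethylsilyl)oxy]-1-[(1S,4aS,7S,7aR)-1-[(tert-butyldimethylsilyl)oxy]-4,7-dimethyl-1,4a,5,6,7,7a-hexahydrocyclopenta[c]pyran-3-yl]-3-methylbutan-1-one, via vinyllithium 15 (not isolated)
Conditions: t-BuLi, THF/pentane, −78 to 0 °C; recool to −78 °C, add 14; aq. NH4Cl
Reagents that add atoms: none
Why: α-Lithiation of a cyclic enol ether (oxygen-directed removal of the vinylic C3–H by t-BuLi, as for dihydropyran and glycals) followed by Weinreb ketone synthesis, in which the chelated tetrahedral intermediate prevents over-addition and enolisation, so the acyl group should enter at C3 with the α-silyloxy stereocentre intact.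

Step 10
Reactants: 17 1-(2-hydroxy-6-methylphenyl)ethan-1-one
Product: 18 4-hydroxy-5-methyl-2H-chromen-2-one
Conditions: NaH, diethyl carbonate, toluene, 110 °C; aq. HCl
Reagents that add atoms: diethyl carbonate CCOC(=O)OCC
Why: Claisen-type C-acylation of the ketone enolate with diethyl carbonate followed by lactonisation onto the phenoxide is the standard route from 2-hydroxyacetophenones to 4-hydroxycoumarins and forms no stereocentre.

Step 11
Reactants: 16 (2R)-2-[(tert-butyldimethylsilyl)oxy]-1-[(1S,4aS,7S,7aR)-1-[(tert-butyldimethylsilyl)oxy]-4,7-dimethyl-1,4a,5,6,7,7a-hexahydrocyclopenta[c]pyran-3-yl]-3-methylbutan-1-one; 18 4-hydroxy-5-methyl-2H-chromen-2-one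
Product: 20 3-[(1R,4aS,7S,7aR)-3-{(2R)-2-[(tert-butyldimethylsilyl)oxy]-3-methylbutanoyl}-4,7-dimethyl-1,4a,5,6,7,7a-hexahydrocyclopenta[c]pyran-1-yl]-4-hydroxy-5-methyl-2H-chromen-2-one, via oxocarbenium ion 19 (not isolated)
Conditions: Sc(OTf)3 (cat.), 4 Å MS, CH2Cl2, −20 °C to rt
Reagents that add atoms: none
Why: Lewis-acid ionisation of the anomeric silyl acetal gives oxocarbenium ion 19, which is captured at carbon by the enol C3 of 18 (Friedel–Crafts-type C-alkylation as in aryl C-glycoside synthesis, any O-alkylated product reverting and rearranging O to C under the acid), with attack on the convex face of the cis-fused bicycle, cis to H-7a and anti to the cyclopentane ring, setting the (1R) centre, which should also be the thermodynamically preferred arrangement.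

Step 12
Reactants: 20 3-[(1R,4aS,7S,7aR)-3-{(2R)-2-[(tert-butyldimethylsilyl)oxy]-3-methylbutanoyl}-4,7-dimethyl-1,4a,5,6,7,7a-hexahydrocyclopenta[c]pyran-1-yl]-4-hydroxy-5-methyl-2H-chromen-2-one
Product: 21 4-hydroxy-3-{(1R,4aS,7S,7aR)-3-[(2R)-2-hydroxy-3-methylbutanoyl]-4,7-dimethyl-1,4a,5,6,7,7a-hexahydrocyclopenta[c]pyran-1-yl}-5-methyl-2H-chromen-2-one (CNP0214255.1)
Conditions: HF·pyridine, pyridine, THF, 0 °C to rt
Reagents that add atoms: none
Why: Desilylation by Si–F bond formation frees the secondary alcohol under mildly acidic conditions that avoid base-induced epimerisation of the α-hydroxy ketone and retro-oxa-Michael opening at C1.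

**Compound list**
1 | (3S)-3,7-dimethyloct-6-enoic acid [(S)-citronellic acid] | C[C@@H](CCC=C(C)C)CC(=O)O | starting material
2 | (3S,6E)-8-hydroxy-3,7-dimethyloct-6-enoic acid | C[C@@H](CC/C=C(\C)CO)CC(=O)O | intermediate
3 | (3S,6E)-8-(acetyloxy)-3,7-dimethyloct-6-enoic acid | C[C@@H](CC/C=C(\C)COC(C)=O)CC(=O)O | intermediate
4 | (3S,6E)-8-(acetyloxy)-3,7-dimethyloct-6-enoyl chloride | C[C@@H](CC/C=C(\C)COC(C)=O)CC(=O)Cl | intermediate
5 | ketene (2E,6S)-2,6-dimethyl-8-oxoocta-2,7-dien-1-yl acetate | C[C@@H](CC/C=C(\C)COC(C)=O)C=C=O | intermediate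
6 | [(1S,4S,5R,7S)-4,7-dimethyl-6-oxobicyclo[3.2.0]heptan-7-yl]methyl acetate | O=C1[C@H]2[C@H](CC[C@@H]2C)[C@@]1(C)COC(C)=O | intermediate
7 | (1S,4S,5R,6R,7S)-7-(hydroxymethyl)-4,7-dimethylbicyclo[3.2.0]heptan-6-ol | O[C@@H]1[C@H]2[C@H](CC[C@@H]2C)[C@@]1(C)CO | intermediate
8 | (1S,4S,5R,6R,7R)-6-hydroxy-4,7-dimethylbicyclo[3.2.0]heptane-7-carbaldehyde | O[C@@H]1[C@H]2[C@H](CC[C@@H]2C)[C@@]1(C)C=O | intermediate
9 | iridodial, (1R,2S,5R)-2-methyl-5-(1-oxopropan-2-yl)cyclopentane-1-carbaldehyde (side-chain epimers) | O=C[C@@H]1[C@@H](C)CC[C@@H]1C(C)C=O | intermediate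
10 | (1R,4aS,7S,7aR)-4,7-dimethyl-1,4a,5,6,7,7a-hexahydrocyclopenta[c]pyran-1-ol (nepetalactol) | CC1=CO[C@@H](O)[C@H]2[C@@H]1CC[C@@H]2C | intermediate
11 | tert-butyl{[(1S,4aS,7S,7aR)-4,7-dimethyl-1,4a,5,6,7,7a-hexahydrocyclopenta[c]pyran-1-yl]oxy}dimethylsilane | CC1=CO[C@@H](O[Si](C)(C)C(C)(C)C)[C@H]2[C@@H]1CC[C@@H]2C | intermediate
12 | (2R)-2-hydroxy-3-methylbutanoic acid | CC(C)[C@@H](O)C(=O)O | starting material
13 | (2R)-2-hydroxy-N-methoxy-N,3-dimethylbutanamide | CC(C)[C@@H](O)C(=O)N(C)OC | intermediate
14 | (2R)-2-[(tert-butyldimethylsilyl)oxy]-N-methoxy-N,3-dimethylbutanamide | CC(C)[C@@H](O[Si](C)(C)C(C)(C)C)C(=O)N(C)OC | intermediate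
15 | 3-lithio derivative of 11 (vinyllithium) | CC1=C([Li])O[C@@H](O[Si](C)(C)C(C)(C)C)[C@H]2[C@@H]1CC[C@@H]2C | intermediate
16 | (2R)-2-[(tert-butyldimethylsilyl)oxy]-1-[(1S,4aS,7S,7aR)-1-[(tert-butyldimethylsilyl)oxy]-4,7-dimethyl-1,4a,5,6,7,7a-hexahydrocyclopenta[c]pyran-3-yl]-3-methylbutan-1-one | CC1=C(C(=O)[C@H](O[Si](C)(C)C(C)(C)C)C(C)C)O[C@@H](O[Si](C)(C)C(C)(C)C)[C@H]2[C@@H]1CC[C@@H]2C | intermediate
17 | 1-(2-hydroxy-6-methylphenyl)ethan-1-one | CC(=O)c1c(C)cccc1O | starting material
18 | 4-hydroxy-5-methyl-2H-chromen-2-one | Cc1cccc2oc(=O)cc(O)c12 | intermediate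
19 | oxocarbenium ion from 16 (C1=O2 cation) | CC1=C(C(=O)[C@H](O[Si](C)(C)C(C)(C)C)C(C)C)[O+]=C[C@H]2[C@@H]1CC[C@@H]2C | intermediate
20 | 3-[(1R,4aS,7S,7aR)-3-{(2R)-2-[(tert-butyldimethylsilyl)oxy]-3-methylbutanoyl}-4,7-dimethyl-1,4a,5,6,7,7a-hexahydrocyclopenta[c]pyran-1-yl]-4-hydroxy-5-methyl-2H-chromen-2-one | CC1=C(C(=O)[C@H](O[Si](C)(C)C(C)(C)C)C(C)C)O[C@@H](c2c(O)c3c(C)cccc3oc2=O)[C@H]2[C@@H]1CC[C@@H]2C | intermediate
21 | 4-hydroxy-3-{(1R,4aS,7S,7aR)-3-[(2R)-2-hydroxy-3-methylbutanoyl]-4,7-dimethyl-1,4a,5,6,7,7a-hexahydrocyclopenta[c]pyran-1-yl}-5-methyl-2H-chromen-2-one | CC1=C(C(=O)[C@H](O)C(C)C)O[C@@H](c2c(O)c3c(C)cccc3oc2=O)[C@H]2[C@@H]1CC[C@@H]2C | target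

**Step count and risks**
Total steps: 12. Longest linear sequence: 9 (steps 1–6, 9, 11, 12).

Step 9 is the most likely to fail. The doubly α-branched amide may accept the hindered vinyllithium only slowly, so that 15 is consumed by proton transfer, and deprotonation of 11 may be incomplete. The fallback replaces acyl substitution by carbonyl addition and oxidation. It sets out from 14, which DIBAL-H (CH2Cl2, −78 °C) should reduce to (2R)-2-[(tert-butyldimethylsilyl)oxy]-3-methylbutanal F4. Vinyllithium 15, generated from 11 as before, adds to this less hindered and more electrophilic aldehyde to give the allylic alcohol (2R)-2-[(tert-butyldimethylsilyl)oxy]-1-[(1S,4aS,7S,7aR)-1-[(tert-butyldimethylsilyl)oxy]-4,7-dimethyl-1,4a,5,6,7,7a-hexahydrocyclopenta[c]pyran-3-yl]-3-methylbutan-1-ol F5 as a mixture of carbinol epimers. Dess–Martin periodinane buffered with NaHCO3 oxidises F5, and the fallback comes back at 16.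

Step 11 is the second risk. Ionisation of the acyl-deactivated silyl acetal may be slow, alkylation may stop at oxygen, and the Lewis acid may strip the side-chain silyl ether. The fallback changes from oxocarbenium substitution to a condensation manifold. It sets out from 16, from which HF·pyridine removes both silyl groups to give the lactol (2R)-2-hydroxy-1-[(1R,4aS,7S,7aR)-1-hydroxy-4,7-dimethyl-1,4a,5,6,7,7a-hexahydrocyclopenta[c]pyran-3-yl]-3-methylbutan-1-one F6. With ethylenediammonium diacetate (cat.) in CH2Cl2 and one equivalent of 18 added slowly, the ring-opened aldehyde form of F6 undergoes Knoevenagel condensation to the alkylidene chromane-2,4-dione F7 (not isolated). The enolised diketone of F7 closes by reversible 6-exo oxa-Michael addition under thermodynamic control at C1, and the fallback comes back directly at 21.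

Step 3 is the third risk. Facial selectivity of the high-temperature ketene cycloaddition with respect to the chain methyl group may be poor, and the alkene bearing the allylic acetate may react sluggishly, giving ketene oligomers. The fallback uses a keteniminium [2+2] cycloaddition, which is more electrophilic and proceeds at lower temperature through a tighter transition state. It sets out from 3, which pyrrolidine and EDC convert into the amide (2E,6S)-2,6-dimethyl-8-oxo-8-(pyrrolidin-1-yl)oct-2-en-1-yl acetate F1. Tf2O and 2,4,6-collidine in 1,2-dichloroethane at 80 °C generate the keteniminium triflate F2, which cyclises to the cyclobutaniminium triflate F3. Aqueous NaHCO3 hydrolysis brings the fallback back at 6.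

**Further compounds**
F1 | step 3 | (2E,6S)-2,6-dimethyl-8-oxo-8-(pyrrolidin-1-yl)oct-2-en-1-yl acetate | C[C@@H](CC/C=C(\C)COC(C)=O)CC(=O)N1CCCC1
F2 | step 3 | keteniminium triflate from F1 | C[C@@H](CC/C=C(\C)COC(C)=O)C=C=[N+]1CCCC1.[O-]S(=O)(=O)C(F)(F)F
F3 | step 3 | cyclobutaniminium triflate, pyrrolidinium analogue of 6 | C1CC[N+](=C2[C@H]3[C@H](CC[C@@H]3C)[C@@]2(C)COC(C)=O)C1.[O-]S(=O)(=O)C(F)(F)F
F4 | step 9 | (2R)-2-[(tert-butyldimethylsilyl)oxy]-3-methylbutanal | CC(C)[C@@H](O[Si](C)(C)C(C)(C)C)C=O
F5 | step 9 | (2R)-2-[(tert-butyldimethylsilyl)oxy]-1-[(1S,4aS,7S,7aR)-1-[(tert-butyldimethylsilyl)oxy]-4,7-dimethyl-1,4a,5,6,7,7a-hexahydrocyclopenta[c]pyran-3-yl]-3-methylbutan-1-ol (carbinol epimers) | CC1=C(C(O)[C@H](O[Si](C)(C)C(C)(C)C)C(C)C)O[C@@H](O[Si](C)(C)C(C)(C)C)[C@H]2[C@@H]1CC[C@@H]2C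
F6 | step 11 | (2R)-2-hydroxy-1-[(1R,4aS,7S,7aR)-1-hydroxy-4,7-dimethyl-1,4a,5,6,7,7a-hexahydrocyclopenta[c]pyran-3-yl]-3-methylbutan-1-one | CC1=C(C(=O)[C@H](O)C(C)C)O[C@@H](O)[C@H]2[C@@H]1CC[C@@H]2C
F7 | step 11 | alkylidene chromane-2,4-dione, ring-opened Knoevenagel adduct of F6 and 18 | Cc1cccc2OC(=O)C(=C[C@@H]3[C@@H](C)CC[C@@H]3C(C)C(=O)C(=O)[C@H](O)C(C)C)C(=O)c12
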